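## Analysis of the target

The target is a 2,6-diaryl-3,7-dioxabicyclo[3.3.0]octane (furofuran lignan skeleton): two cis-fused tetrahydrofurans, ring A (C1, C2, O3, C4, C5) and ring B (C1, C5, C6, O7, C8), sharing the C1–C5 bond. It has four contiguous stereocentres: C1 (S, fully substituted, acetoxy), C2 (R, guaiacyl), C5 (R) and C6 (S, veratryl). The acetoxy group and H5 are cis, and both aryl groups lie on the convex face, so the C2 aryl group is cis to the C1 oxygen and the C6 aryl group is cis to H5. The two aryl groups differ (free phenol against methyl ether), so the halves cannot come from a dimerisation and must be brought in one after the other. Sensitive points are the two benzylic ether carbons (ionisation and epimerisation under acid), the para-hydroxybenzyl ether at C2 (quinone-methide opening once the phenol is free), and the tertiary acetate (lost with hydride or strong base, and only accessible by acylating a tertiary alcohol). The hard part is the fully substituted, oxygenated C1 next to benzylic C2, with defined relative and absolute configuration. The strategy rests on one feature: the vicinal C1–O and C2–O3 bonds are what a C1–C2 epoxide delivers when it is opened at C2 by oxygen, and C4 sits where a carboxyl group can be that oxygen. The alkene behind this epoxide, with the C5 methylene carrying the C4 carboxyl and the C8 hydroxymethyl group both on C1, is an (E)-arylidene succinate (Stobbe-type) reduced at one ester.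

## Retrosynthetic reasoning

**21 to 19 (no skeletal bond cut).** The phenol of 21 is uncovered last, from silyl ether 20. A free para-hydroxyl would make the C2–O3 bond labile and would be acetylated before the hindered C1 hydroxyl. The acetate is put on tertiary alcohol 19 only after all hydride and Lewis-acid steps are over.

**19 to 17 (oxidation level of C4).** The C4 methylene of 19 is traced to lactol 18 and then to lactone 17. A carbonyl at C4 makes C5 an enolisable carbon and lets ring A be closed as a lactone. The forward steps are a partial hydride reduction and an ionic reduction of the lactol.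

**17 to 15 (cut C6–O7).** Ring B is opened at the benzylic C6–O7 bond and not at O7–C8. C6 carries the electron-rich veratryl group, so a C6 carbinol ionises easily and the C8 hydroxyl captures the cation. The carbinol configuration therefore need not be controlled. The diol needed for this (in triol 16) is stored as the acetonide in 15.

**15 to 12 and 13 (cut C5–C6).** This is an aldol disconnection between the lactone enolate 14 and veratraldehyde 13. It brings in the second aryl group as a commercial aldehyde at a late, convergent point. The forward reaction must place the new bond at C5 cis to C8, since only that arrangement can give the cis-fused bicycle.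

**12 to 11 (protecting group).** The acetonide ties the tertiary C1 hydroxyl to the primary C8 hydroxyl. It removes two acidic protons before enolate chemistry and fixes the lactone on O3.

**11 to 10 (cut C2–O3, the key disconnection).** The lactone oxygen–C2 bond and the C1 hydroxyl are traced to the C1–C2 epoxide of 10, with the tert-butyl ester at C4 as the internal nucleophile. The cut is made here because an epoxide is the one precursor that delivers both C–O bonds stereospecifically. C2 is set by inversion and C1 is carried over unchanged. The forward reaction must attack C2, not C1, and must stay SN2-like.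

**10 to 9 (epoxide to alkene).** The epoxide comes from the (E)-allylic alcohol 9 by a reagent-controlled asymmetric epoxidation, directed by the C8 hydroxyl. This sets the absolute configuration of C1 and C2 in one step.

**9 to 8 (oxidation level of C8).** The allylic alcohol comes from the conjugated ethyl ester of 8. The forward reduction must spare the tert-butyl ester, which differs both sterically and electronically.

**8 to 2 and 6 (cut C1=C2).** The arylidene succinate is cut at the double bond into silylated vanillin 2 and phosphonosuccinate 6. A classical Stobbe condensation would need hot alkoxide, which an aryl silyl ether is not expected to survive, and a further esterification. The phosphonate olefination gives the same (E)-isomer with the two esters already differentiated.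

**6 to 3 and 4; 2 to 1.** Phosphonate 6 is the C-alkylation product of 3 with bromoacetate 4. Aldehyde 2 is silylated vanillin 1.

## Alternatives that were turned down

**Alternative 1:** Both benzylic C–O bonds (C2–O3 and C6–O7) are cut at once. This leads back to the open-chain triol A2, (2S,3S)-3-[(3,4-dimethoxyphenyl)methyl]-2-[(4-hydroxy-3-methoxyphenyl)methyl]butane-1,2,4-triol, with C1 and C5 already in place.
- Forward key step: an anodic oxidation mediated by a catalytic quinone would turn the guaiacyl CH2 into a para-quinone methide and the veratryl CH2 into a benzylic cation. The C4 and C8 hydroxyls would capture them and give the 1-hydroxy furofuran A1. A1 is one acetylation from the target, in practice two operations because the phenol acetylates first.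
- For: two rings and two stereocentres in one step, no protecting group on the phenol, no stoichiometric oxidant, and the shortest endgame. On step and redox economy this plan is stronger than the chosen one.
- Against: the key step does not make C1 or C5, so the tertiary-alcohol stereocentre must still be built into A2 by separate asymmetric chemistry. C2 and C6 would both depend on which face of a planar intermediate the hydroxyl adds to, and 2,6-diaryl furofurans offer only a small exo preference. The veratryl CH2 has no free phenol and is harder to oxidise than the benzylic ether C–H bonds of the product, so over-oxidation is likely. A free electron-rich phenol at an anode is also prone to radical coupling.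
- Comparison: the chosen strategy is longer, but it sets C2 by a stereospecific inversion, leaves only C6 to a cation closure, and keeps the phenol masked to the last step.

**Alternative 2:** Ring A is cut at C1–C2 and C4–C5, with O3 inserted afterwards.
- Forward key step: an arylketene released from acid chloride A4 by an amine base would add across the C1=C5 bond of silyl enol ether A5, a (2S)-2-veratryl-4-silyloxy-2,5-dihydrofuran. This gives the cis-fused cyclobutanone A3. A Baeyer–Villiger oxidation would then insert O3 between C2 and the carbonyl carbon, which becomes C4.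
- For: the fully substituted C1 and two C–C bonds form in one convergent step. The ring fusion must be cis, the polarity of the partners gives the right regiochemistry, and the ketene should add anti to the C6 aryl group. In convergence this plan is stronger than the chosen, linear one.
- Against: A5 must be made enantiopure from a β-alkoxy ketone that can lose its C6 configuration by retro-oxa-Michael opening and can enolise toward C8 as well as C5. Monoaryl ketenes dimerise readily and are poor partners for silyl enol ethers. The cycloaddition normally puts the ketene substituent on the concave face, so C2 must be corrected by enolisation with an uncertain thermodynamic bias. The Baeyer–Villiger step must choose between two secondary migrating carbons in the presence of two electron-rich arenes. Lactone reduction, acylation and desilylation are still needed afterwards, so nothing is saved at the end.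
- Comparison: the chosen route assigns each stereocentre to a well-understood event (reagent-controlled epoxidation for C1, inversion for C2, substrate control for C5 and C6), at the price of a longer linear sequence.

**Alternative 3:** The C5–C6 bond is cut in a precursor where C6 is already bonded to O7: the spiro veratrylidene acetal A7, which would be made from diol lactone 11 of the chosen route.
- Forward key step: a silyl triflate and a tertiary amine would convert the lactone into its silyl ketene acetal and ionise the acetal to an oxocarbenium ion tethered through O7–C8. Attack of C5 on C6 would close ring B and free the C1 oxygen, giving the bicyclic hydroxy lactone A6, identical with 17.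
- For: it shares the key step and everything before it with the chosen plan, replaces three steps (acetonide, aldol, acid closure) by two, needs no C6 carbinol, and can only give the cis-fused product. On step count between 11 and 17 it is stronger.
- Against: the C5–C6 bond must form while C6=O7 lies inside the forming five-membered ring, an endo closure on an oxocarbenium ion that is geometrically disfavoured. The ionised acetal can also open toward the C1 oxygen. The silyl ketene acetal carries a β-leaving group at C1 under Lewis-acid conditions. The C6 configuration would depend on an untested transition state.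
- Comparison: the chosen strategy spends one more step, but it closes ring B by oxygen attack on a cation whose π-system (C6–aryl) is outside the ring, a favoured 5-exo mode, after an ordinary intermolecular aldol.

Key step: step 6

Remark: TBS = tert-butyldimethylsilyl and Ar = 4-[(tert-butyldimethylsilyl)oxy]-3-methoxyphenyl; atoms of open-chain and monocyclic compounds are called by their target numbers (C1 acetoxy bridgehead, C2, O3, C4, C5, C6, O7, C8), and 15 and 16 (at C6) and 18 (at C4) are carried as epimer mixtures because those centres are reset or removed in the next step.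

## Route

Step 1
Reactants: 1 vanillin (4-hydroxy-3-methoxybenzaldehyde)
Product: 2 4-[(tert-butyldimethylsilyl)oxy]-3-methoxybenzaldehyde
Conditions: TBSCl, imidazole, DMF, rt
Reagents that add atoms: tert-butyldimethylsilyl chloride, CC(C)(C)[Si](C)(C)Cl
Why: Standard imidazole-promoted silylation of a phenol; the aryl silyl ether masks the phenol through the hydride, enolate and Lewis-acid steps and makes the para oxygen a weaker donor than an alkyl ether would be.

Step 2
Reactants: 3 triethyl phosphonoacetate; 4 tert-butyl bromoacetate
Product: 6 4-tert-butyl 1-ethyl 2-(diethoxyphosphoryl)butanedioate (racemic), via sodium phosphonoacetate carbanion 5 (not isolated)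
Conditions: NaH, THF, 0 °C; then 4, 0 °C → rt
Reagents that add atoms: none
Why: SN2 C-alkylation of a stabilised phosphonate carbanion with an α-bromo ester, the usual way to phosphonosuccinates; it gives the two ester groups already differentiated.

Step 3
Reactants: 6 4-tert-butyl 1-ethyl 2-(diethoxyphosphoryl)butanedioate; 2 4-[(tert-butyldimethylsilyl)oxy]-3-methoxybenzaldehyde
Product: 8 4-tert-butyl 1-ethyl (2E)-2-(Ar-methylidene)butanedioate, via sodium phosphonosuccinate carbanion 7 (not isolated)
Conditions: NaH (1.0 equiv), THF, 0 °C; then 2, 0 °C → rt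
Reagents that add atoms: none
Why: Horner–Wadsworth–Emmons olefination; with an aromatic aldehyde an α-substituted phosphonoacetate should give mainly the (E)-alkylidene succinate (aryl trans to the conjugated ester), the isomer a Stobbe condensation also gives. The conditions leave the aryl silyl ether alone, and any minor (Z)-isomer is removed by chromatography.

Step 4
Reactants: 8 4-tert-butyl 1-ethyl (2E)-2-(Ar-methylidene)butanedioate
Product: 9 tert-butyl (3E)-4-Ar-3-(hydroxymethyl)but-3-enoate
Conditions: i-Bu2AlH (2.2 equiv), CH2Cl2, −78 °C; aq. potassium sodium tartrate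
Reagents that add atoms: none
Why: 1,2-Reduction of a conjugated ethyl ester to the allylic alcohol by a dialkylaluminium hydride; at −78 °C the hindered tert-butyl ester reacts much more slowly, and the alkene geometry is not touched.

Step 5
Reactants: 9 tert-butyl (3E)-4-Ar-3-(hydroxymethyl)but-3-enoate
Product: 10 tert-butyl 2-[(2S,3S)-3-Ar-2-(hydroxymethyl)oxiran-2-yl]acetate
Conditions: Ti(Oi-Pr)4 (0.1 equiv), L-(+)-diethyl tartrate (0.12 equiv), t-BuOOH (2 equiv, in decane), 4 Å MS, CH2Cl2, −25 °C
Reagents that add atoms: tert-butyl hydroperoxide, CC(C)(C)OO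
Why: Katsuki–Sharpless asymmetric epoxidation of a 2-substituted (E)-3-aryl allylic alcohol, a well-behaved substrate class; the L-(+)-tartrate ligand should give the (2S,3S)-epoxide (C1 S, C2 S), as it does with other (E)-2-alkyl-3-aryl allylic alcohols. Catalytic titanium with sieves at low temperature limits Lewis-acid opening of the electron-rich aryl epoxide, which is used crude.

Step 6
Reactants: 10 tert-butyl 2-[(2S,3S)-3-Ar-2-(hydroxymethyl)oxiran-2-yl]acetate
Product: 11 (4S,5R)-5-Ar-4-hydroxy-4-(hydroxymethyl)oxolan-2-one
Conditions: camphor-10-sulfonic acid (0.1 equiv), 4 Å MS, CH2Cl2, 0 °C → rt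
Reagents that add atoms: none
Why: Camphorsulfonic acid protonates the epoxide oxygen, the benzylic C2–O bond lengthens, and the carbonyl oxygen of the tert-butyl ester attacks C2 from the side opposite the departing oxygen to give a 2-tert-butoxy-oxolan-2-ylium ion, which sheds the tert-butyl group as 2-methylpropene and returns the proton. The closest known reaction type is the acid-promoted lactonisation of aryl epoxides by a neighbouring tert-butyl ester or tert-butyl carbonate after a Sharpless epoxidation, a relative of halolactonisation. Ring A (C1, C2, O3, C4, C5) closes as a γ-lactone in a 5-endo mode with respect to the epoxide, since both epoxide carbons end up in the new ring; this is acceptable here because the C2–O bond is already largely broken in the transition state. C2 is set by inversion (S in 10 becomes R in 11, only the oxygen partner changing), and C1 keeps its configuration because its C–O bond is never broken. With the (E)-geometry of 9 this places the aryl group cis to the C1 hydroxyl and trans to C8, as the target requires. The step needs attack at C2 and not at C1, which is secured by the benzylic position and by ring size, since attack at C1 would give a β-lactone at a fully substituted carbon. It also needs an SN2-like opening and not a free cation or a 1,2-shift, which is helped by the silyl ether (a weaker para donor than an alkyl ether), the meta methoxy group, a non-polar solvent, low temperature and a nucleophile held three atoms from C1. The C8 hydroxyl cannot compete, because its attack at C2 would give an oxetane.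

Step 7
Reactants: 11 (4S,5R)-5-Ar-4-hydroxy-4-(hydroxymethyl)oxolan-2-one
Product: 12 (5S,6R)-6-Ar-2,2-dimethyl-1,3,7-trioxaspiro[4.4]nonan-8-one
Conditions: Me2C(OMe)2, pyridinium p-toluenesulfonate (cat.), CH2Cl2, rt
Reagents that add atoms: 2,2-dimethoxypropane, COC(C)(C)OC
Why: Acid-catalysed transketalisation of the 1,2-diol (tertiary C1 hydroxyl, primary C8 hydroxyl) to the dioxolane; it removes the hydroxyl protons before enolate chemistry and prevents translactonisation onto the C8 oxygen.

Step 8
Reactants: 12 (5S,6R)-6-Ar-2,2-dimethyl-1,3,7-trioxaspiro[4.4]nonan-8-one; 13 veratraldehyde (3,4-dimethoxybenzaldehyde)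
Product: 15 (5S,6R,9R)-6-Ar-9-[(3,4-dimethoxyphenyl)(hydroxy)methyl]-2,2-dimethyl-1,3,7-trioxaspiro[4.4]nonan-8-one (both carbinol epimers), via lithium enolate of the lactone 14 (not isolated)
Conditions: LiN(i-Pr)2 (1.1 equiv), THF, −78 °C; then 13, −78 °C; AcOH quench at −78 °C
Reagents that add atoms: none
Why: Lithium enolate aldol addition of a γ-lactone; the aldehyde should add to C5 on the face opposite the C2 aryl group and the dioxolane oxygen, that is cis to C8 (C5 R), the only arrangement that can give the cis-fused bicycle. C6 is left as a mixture because the next step ionises it, and the low temperature keeps β-elimination of the dioxolane oxygen slow.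

Step 9
Reactants: 15 (5S,6R,9R)-6-Ar-9-[(3,4-dimethoxyphenyl)(hydroxy)methyl]-2,2-dimethyl-1,3,7-trioxaspiro[4.4]nonan-8-one
Product: 17 (1S,2R,5R,6S)-2-Ar-6-(3,4-dimethoxyphenyl)-1-hydroxy-3,7-dioxabicyclo[3.3.0]octan-4-one, via triol lactone 16 (not isolated)
Conditions: CF3CO2H, H2O (a few equiv), CH2Cl2, 0 °C → rt
Reagents that add atoms: none
Why: Acid-catalysed acetonide hydrolysis followed by SN1 etherification: the C6 carbinol ionises to a veratryl-stabilised cation, which the C8 hydroxyl captures in a 5-exo closure of ring B (C6–O7). The aryl group should take the exo position, trans to C4 on the new ring, as in related cation closures to furofuranones, so both C6 epimers of 15 should converge on C6 S.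

Step 10
Reactants: 17 (1S,2R,5R,6S)-2-Ar-6-(3,4-dimethoxyphenyl)-1-hydroxy-3,7-dioxabicyclo[3.3.0]octan-4-one
Product: 18 (1S,2R,5R,6S)-2-Ar-6-(3,4-dimethoxyphenyl)-3,7-dioxabicyclo[3.3.0]octane-1,4-diol (both C4 epimers)
Conditions: i-Bu2AlH (3 equiv), CH2Cl2, −78 °C; aq. potassium sodium tartrate
Reagents that add atoms: none
Why: Partial reduction of a γ-lactone to the lactol; one equivalent of hydride is used up by the C1 hydroxyl, and the aluminium hemiacetal is stable at −78 °C, so the reduction stops at the aldehyde oxidation level.

Step 11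
Reactants: 18 (1S,2R,5R,6S)-2-Ar-6-(3,4-dimethoxyphenyl)-3,7-dioxabicyclo[3.3.0]octane-1,4-diol
Product: 19 (1S,2R,5R,6S)-2-Ar-6-(3,4-dimethoxyphenyl)-3,7-dioxabicyclo[3.3.0]octan-1-ol
Conditions: Et3SiH (3 equiv), BF3·OEt2 (2 equiv), CH2Cl2, −78 → −30 °C
Reagents that add atoms: none
Why: Ionic hydrogenation of a lactol: BF3 generates the C4 oxocarbenium ion and the silane reduces it to the cyclic ether. No stereocentre is formed, and at low temperature the oxocarbenium ion should form faster than either benzylic ether ionises.

Step 12
Reactants: 19 (1S,2R,5R,6S)-2-Ar-6-(3,4-dimethoxyphenyl)-3,7-dioxabicyclo[3.3.0]octan-1-ol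
Product: 20 (1S,2R,5R,6S)-2-Ar-6-(3,4-dimethoxyphenyl)-3,7-dioxabicyclo[3.3.0]octan-1-yl acetate
Conditions: Ac2O (excess), 4-(dimethylamino)pyridine (1 equiv), Et3N, CH2Cl2, rt → 40 °C
Reagents that add atoms: acetic anhydride, CC(=O)OC(C)=O
Why: Acylation of a tertiary alcohol through the N-acetylpyridinium ion; the C1 hydroxyl is the only free hydroxyl because the phenol is still silylated, and C1 is not touched stereochemically. A hindered bridgehead alcohol needs stoichiometric 4-(dimethylamino)pyridine and time.

Step 13
Reactants: 20 (1S,2R,5R,6S)-2-Ar-6-(3,4-dimethoxyphenyl)-3,7-dioxabicyclo[3.3.0]octan-1-yl acetate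
Product: 21 (1S,2R,5R,6S)-6-(3,4-dimethoxyphenyl)-2-(4-hydroxy-3-methoxyphenyl)-3,7-dioxabicyclo[3.3.0]octan-1-yl acetate (CNP0107105.1)
Conditions: Bu4NF (1.1 equiv), AcOH (1.2 equiv), THF, 0 °C
Reagents that add atoms: none
Why: Fluoride cleavage of an aryl silyl ether; buffering with AcOH keeps the phenoxide concentration low, so the tertiary acetate and the para benzylic ether (quinone-methide pathway) should not be endangered.

## Compound list

1 | vanillin (4-hydroxy-3-methoxybenzaldehyde) | COc1cc(C=O)ccc1O | starting material
2 | 4-[(tert-butyldimethylsilyl)oxy]-3-methoxybenzaldehyde | COc1cc(C=O)ccc1O[Si](C)(C)C(C)(C)C | intermediate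
3 | triethyl phosphonoacetate | CCOC(=O)CP(=O)(OCC)OCC | starting material
4 | tert-butyl bromoacetate | CC(C)(C)OC(=O)CBr | starting material
5 | sodium phosphonoacetate carbanion (sodium salt of 3) | [Na+].CCOC(=O)[CH-]P(=O)(OCC)OCC | intermediate
6 | 4-tert-butyl 1-ethyl 2-(diethoxyphosphoryl)butanedioate (racemic) | CCOC(=O)C(CC(=O)OC(C)(C)C)P(=O)(OCC)OCC | intermediate
7 | sodium phosphonosuccinate carbanion (sodium salt of 6) | [Na+].CCOC(=O)[C-](CC(=O)OC(C)(C)C)P(=O)(OCC)OCC | intermediate
8 | 4-tert-butyl 1-ethyl (2E)-2-({4-[(tert-butyldimethylsilyl)oxy]-3-methoxyphenyl}methylidene)butanedioate | CCOC(=O)/C(CC(=O)OC(C)(C)C)=C/c1ccc(O[Si](C)(C)C(C)(C)C)c(OC)c1 | intermediate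
9 | tert-butyl (3E)-4-{4-[(tert-butyldimethylsilyl)oxy]-3-methoxyphenyl}-3-(hydroxymethyl)but-3-enoate | COc1cc(/C=C(/CO)CC(=O)OC(C)(C)C)ccc1O[Si](C)(C)C(C)(C)C | intermediate
10 | tert-butyl 2-[(2S,3S)-3-{4-[(tert-butyldimethylsilyl)oxy]-3-methoxyphenyl}-2-(hydroxymethyl)oxiran-2-yl]acetate | COc1cc([C@@H]2O[C@]2(CO)CC(=O)OC(C)(C)C)ccc1O[Si](C)(C)C(C)(C)C | intermediate
11 | (4S,5R)-5-{4-[(tert-butyldimethylsilyl)oxy]-3-methoxyphenyl}-4-hydroxy-4-(hydroxymethyl)oxolan-2-one | COc1cc([C@H]2OC(=O)C[C@]2(O)CO)ccc1O[Si](C)(C)C(C)(C)C | intermediate
12 | (5S,6R)-6-{4-[(tert-butyldimethylsilyl)oxy]-3-methoxyphenyl}-2,2-dimethyl-1,3,7-trioxaspiro[4.4]nonan-8-one | COc1cc([C@H]2OC(=O)C[C@@]23OC(C)(C)OC3)ccc1O[Si](C)(C)C(C)(C)C | intermediate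
13 | veratraldehyde (3,4-dimethoxybenzaldehyde) | COc1ccc(C=O)cc1OC | starting material
14 | lithium (5S,6R)-6-{4-[(tert-butyldimethylsilyl)oxy]-3-methoxyphenyl}-2,2-dimethyl-1,3,7-trioxaspiro[4.4]non-8-en-8-olate (lithium enolate of 12) | [Li+].COc1cc([C@H]2OC([O-])=C[C@@]23OC(C)(C)OC3)ccc1O[Si](C)(C)C(C)(C)C | intermediate
15 | (5S,6R,9R)-6-{4-[(tert-butyldimethylsilyl)oxy]-3-methoxyphenyl}-9-[(3,4-dimethoxyphenyl)(hydroxy)methyl]-2,2-dimethyl-1,3,7-trioxaspiro[4.4]nonan-8-one (both carbinol epimers) | COc1cc([C@H]2OC(=O)[C@H](C(O)c3ccc(OC)c(OC)c3)[C@@]23OC(C)(C)OC3)ccc1O[Si](C)(C)C(C)(C)C | intermediate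
16 | (3R,4S,5R)-5-{4-[(tert-butyldimethylsilyl)oxy]-3-methoxyphenyl}-3-[(3,4-dimethoxyphenyl)(hydroxy)methyl]-4-hydroxy-4-(hydroxymethyl)oxolan-2-one (both carbinol epimers) | COc1cc([C@H]2OC(=O)[C@H](C(O)c3ccc(OC)c(OC)c3)[C@]2(O)CO)ccc1O[Si](C)(C)C(C)(C)C | intermediate
17 | (1S,2R,5R,6S)-2-{4-[(tert-butyldimethylsilyl)oxy]-3-methoxyphenyl}-6-(3,4-dimethoxyphenyl)-1-hydroxy-3,7-dioxabicyclo[3.3.0]octan-4-one | COc1cc([C@H]2OC(=O)[C@@H]3[C@@H](c4ccc(OC)c(OC)c4)OC[C@]23O)ccc1O[Si](C)(C)C(C)(C)C | intermediate
18 | (1S,2R,5R,6S)-2-{4-[(tert-butyldimethylsilyl)oxy]-3-methoxyphenyl}-6-(3,4-dimethoxyphenyl)-3,7-dioxabicyclo[3.3.0]octane-1,4-diol (both C4 epimers) | COc1cc([C@H]2OC(O)[C@@H]3[C@@H](c4ccc(OC)c(OC)c4)OC[C@]23O)ccc1O[Si](C)(C)C(C)(C)C | intermediate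
19 | (1S,2R,5R,6S)-2-{4-[(tert-butyldimethylsilyl)oxy]-3-methoxyphenyl}-6-(3,4-dimethoxyphenyl)-3,7-dioxabicyclo[3.3.0]octan-1-ol | COc1cc([C@H]2OC[C@@H]3[C@@H](c4ccc(OC)c(OC)c4)OC[C@]23O)ccc1O[Si](C)(C)C(C)(C)C | intermediate
20 | (1S,2R,5R,6S)-2-{4-[(tert-butyldimethylsilyl)oxy]-3-methoxyphenyl}-6-(3,4-dimethoxyphenyl)-3,7-dioxabicyclo[3.3.0]octan-1-yl acetate | COc1cc([C@H]2OC[C@@H]3[C@@H](c4ccc(OC)c(OC)c4)OC[C@]23OC(C)=O)ccc1O[Si](C)(C)C(C)(C)C | intermediate
21 | (1S,2R,5R,6S)-6-(3,4-dimethoxyphenyl)-2-(4-hydroxy-3-methoxyphenyl)-3,7-dioxabicyclo[3.3.0]octan-1-yl acetate (CNP0107105.1) | COc1cc([C@H]2OC[C@@H]3[C@@H](c4ccc(OC)c(OC)c4)OC[C@]23OC(C)=O)ccc1O | target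

## Step count and least certain steps

Total step count: 13. Longest linear sequence: 12 steps (vanillin 1 to 21 through steps 1 and 3–13); step 2 is a one-step side branch.

**Step 6 (key step).**
- Risk: loss of stereochemical fidelity at C2 through ionisation to a free benzylic cation, which then closes from either face, or a 1,2-shift of the Meinwald type before the ester oxygen arrives. The para oxygen still stabilises positive charge at C2 and the 5-endo trajectory is strained.
- Fallback (from 10, back at 12): the opening is made intermolecular and chelation-controlled.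
  - Ti(Oi-Pr)4 and PhCO2H in CH2Cl2 open the titanium-bound epoxy alcohol at C2 with inversion (the C3-selective opening of a 2,3-epoxy alcohol by a carboxylic acid) and should give tert-butyl (3S,4R)-4-(benzoyloxy)-4-Ar-3-hydroxy-3-(hydroxymethyl)butanoate F1.
  - 2,2-Dimethoxypropane and pyridinium p-toluenesulfonate tie the C1 and C8 hydroxyls as the dioxolane tert-butyl 2-[(4S)-4-[(R)-(benzoyloxy)(Ar)methyl]-2,2-dimethyl-1,3-dioxolan-4-yl]acetate F2.
  - i-Bu2AlH at −78 °C removes the benzoate reductively without touching the tert-butyl ester, as in step 4, to give tert-butyl 2-[(4S)-4-[(R)-(Ar)(hydroxy)methyl]-2,2-dimethyl-1,3-dioxolan-4-yl]acetate F3.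
  - A catalytic amount of NaH in THF at 0 °C lets the C2 alkoxide close the lactone on the ester, which gives 12 directly.

**Step 5.**
- Risk: Lewis-acid opening of the electron-rich aryl epoxide during the epoxidation or its work-up (by isopropoxide, tartrate or traces of water), and erosion of enantioselectivity if the ester carbonyl competes for titanium.
- Fallback (from 9, back at 10): a dioxirane-mediated Shi epoxidation with KHSO5 (used as the triple salt 2KHSO5·KHSO4·K2SO4) and the L-fructose-derived chiral ketone in buffered aqueous MeCN at 0 °C. It needs no Lewis acid and accepts free allylic alcohols. By analogy with (E)-cinnamyl-type alkenes, which give (R,R)-epoxides with the D-fructose-derived ketone, the antipodal ketone is expected to be the one that gives the (2S,3S)-epoxide. This fallback makes no compound outside the list (F0).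

**Step 8.**
- Risk: β-elimination of the dioxolane oxygen from the enolate (E1cB, giving a butenolide) before the aldehyde is added, or addition on the wrong face of C5.
- Fallback (from 11, back at 17): the C1 oxygen is used as a non-leaving alkoxide.
  - Et3SiCl and imidazole silylate only the primary hydroxyl and give (4S,5R)-5-Ar-4-hydroxy-4-{[(triethylsilyl)oxy]methyl}oxolan-2-one F4.
  - LiN(i-Pr)2 (2.2 equiv) at −78 °C forms the alkoxide–enolate dianion, which cannot eliminate and which, as in Fráter–Seebach alkylations, reacts anti to the oxido group, that is cis to C8. Addition of 13 gives (3R,4S,5R)-5-Ar-3-[(3,4-dimethoxyphenyl)(hydroxy)methyl]-4-hydroxy-4-{[(triethylsilyl)oxy]methyl}oxolan-2-one F5.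
  - Camphorsulfonic acid in wet CH2Cl2 removes the triethylsilyl group and closes ring B through the C6 cation to give 17.

**Step 9.**
- Risk: loss of H5 from the C6 cation to give the conjugated benzylidene lactone, acid-induced ionisation of the lactone C2–O3 bond with scrambling of C2, loss of the aryl silyl ether, or closure on the wrong face of the cation.
- Fallback (from 12, back at 17): the C6 cation is generated oxidatively under neutral conditions.
  - The enolate of 12 is alkylated with 3,4-dimethoxybenzyl bromide to give (5S,6R,9R)-6-Ar-9-[(3,4-dimethoxyphenyl)methyl]-2,2-dimethyl-1,3,7-trioxaspiro[4.4]nonan-8-one F6.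
  - Aqueous AcOH removes the acetonide, with no benzylic alcohol present, and gives (3R,4S,5R)-5-Ar-3-[(3,4-dimethoxyphenyl)methyl]-4-hydroxy-4-(hydroxymethyl)oxolan-2-one F7.
  - 2,3-Dichloro-5,6-dicyano-1,4-benzoquinone (1.1 equiv) in dry CH2Cl2 oxidises the veratryl CH2 to the cation, which the C8 hydroxyl captures to give 17.

**Step 11.**
- Risk: BF3-induced ionisation of the benzylic C2–O3 or C6–O7 bond, leading to epimerisation or to reductive ring opening by the silane.
- Fallback (from 17, back at 19): ring A is re-closed by O-alkylation, so that no C–O bond at C2 is broken.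
  - LiBH4 in THF reduces the lactone to (3S,4R,5S)-3-[(R)-(Ar)(hydroxy)methyl]-5-(3,4-dimethoxyphenyl)-4-(hydroxymethyl)oxolan-3-ol F8.
  - p-Toluenesulfonyl chloride in pyridine at 0 °C sulfonylates only the primary C4 hydroxyl to give [(2S,3R,4S)-4-[(R)-(Ar)(hydroxy)methyl]-2-(3,4-dimethoxyphenyl)-4-hydroxyoxolan-3-yl]methyl 4-methylbenzenesulfonate F9.
  - NaH in THF lets the C2 alkoxide displace the sulfonate in a 5-exo Williamson closure, with retention at C2, to give 19.

**Step 12.**
- Risk: incomplete acylation of the hindered bridgehead tertiary alcohol, with elimination or benzylic ionisation if the reaction is forced by heat or Lewis acid.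
- Fallback (from 19, back at 20): the alcohol is first converted into its alkoxide with LiN(SiMe3)2 in THF at −78 °C and the alkoxide is trapped with acetyl chloride. The reacting species changes from the neutral alcohol to the far more nucleophilic alkoxide. This fallback makes no compound outside the list (F0).

## Further compounds

F1 | step 6 | tert-butyl (3S,4R)-4-(benzoyloxy)-4-{4-[(tert-butyldimethylsilyl)oxy]-3-methoxyphenyl}-3-hydroxy-3-(hydroxymethyl)butanoate | COc1cc([C@@H](OC(=O)c2ccccc2)[C@@](O)(CO)CC(=O)OC(C)(C)C)ccc1O[Si](C)(C)C(C)(C)C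
F2 | step 6 | tert-butyl 2-[(4S)-4-[(R)-(benzoyloxy){4-[(tert-butyldimethylsilyl)oxy]-3-methoxyphenyl}methyl]-2,2-dimethyl-1,3-dioxolan-4-yl]acetate | COc1cc([C@@H](OC(=O)c2ccccc2)[C@@]2(CC(=O)OC(C)(C)C)OC(C)(C)OC2)ccc1O[Si](C)(C)C(C)(C)C
F3 | step 6 | tert-butyl 2-[(4S)-4-[(R)-{4-[(tert-butyldimethylsilyl)oxy]-3-methoxyphenyl}(hydroxy)methyl]-2,2-dimethyl-1,3-dioxolan-4-yl]acetate | COc1cc([C@@H](O)[C@@]2(CC(=O)OC(C)(C)C)OC(C)(C)OC2)ccc1O[Si](C)(C)C(C)(C)C
F0 | step 5 | none | none
F4 | step 8 | (4S,5R)-5-{4-[(tert-butyldimethylsilyl)oxy]-3-methoxyphenyl}-4-hydroxy-4-{[(triethylsilyl)oxy]methyl}oxolan-2-one | COc1cc([C@H]2OC(=O)C[C@]2(O)CO[Si](CC)(CC)CC)ccc1O[Si](C)(C)C(C)(C)C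
F5 | step 8 | (3R,4S,5R)-5-{4-[(tert-butyldimethylsilyl)oxy]-3-methoxyphenyl}-3-[(3,4-dimethoxyphenyl)(hydroxy)methyl]-4-hydroxy-4-{[(triethylsilyl)oxy]methyl}oxolan-2-one (both carbinol epimers) | COc1cc([C@H]2OC(=O)[C@H](C(O)c3ccc(OC)c(OC)c3)[C@]2(O)CO[Si](CC)(CC)CC)ccc1O[Si](C)(C)C(C)(C)C
F6 | step 9 | (5S,6R,9R)-6-{4-[(tert-butyldimethylsilyl)oxy]-3-methoxyphenyl}-9-[(3,4-dimethoxyphenyl)methyl]-2,2-dimethyl-1,3,7-trioxaspiro[4.4]nonan-8-one | COc1cc([C@H]2OC(=O)[C@H](Cc3ccc(OC)c(OC)c3)[C@@]23OC(C)(C)OC3)ccc1O[Si](C)(C)C(C)(C)C
F7 | step 9 | (3R,4S,5R)-5-{4-[(tert-butyldimethylsilyl)oxy]-3-methoxyphenyl}-3-[(3,4-dimethoxyphenyl)methyl]-4-hydroxy-4-(hydroxymethyl)oxolan-2-one | COc1cc([C@H]2OC(=O)[C@H](Cc3ccc(OC)c(OC)c3)[C@]2(O)CO)ccc1O[Si](C)(C)C(C)(C)C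
F8 | step 11 | (3S,4R,5S)-3-[(R)-{4-[(tert-butyldimethylsilyl)oxy]-3-methoxyphenyl}(hydroxy)methyl]-5-(3,4-dimethoxyphenyl)-4-(hydroxymethyl)oxolan-3-ol | COc1cc([C@@H](O)[C@@]2(O)CO[C@H](c3ccc(OC)c(OC)c3)[C@H]2CO)ccc1O[Si](C)(C)C(C)(C)C
F9 | step 11 | [(2S,3R,4S)-4-[(R)-{4-[(tert-butyldimethylsilyl)oxy]-3-methoxyphenyl}(hydroxy)methyl]-2-(3,4-dimethoxyphenyl)-4-hydroxyoxolan-3-yl]methyl 4-methylbenzenesulfonate | COc1cc([C@@H](O)[C@@]2(O)CO[C@H](c3ccc(OC)c(OC)c3)[C@H]2COS(=O)(=O)c2ccc(C)cc2)ccc1O[Si](C)(C)C(C)(C)C
F0 | step 12 | none | none
A1 | alternative 1 | (1S,2R,5R,6S)-6-(3,4-dimethoxyphenyl)-2-(4-hydroxy-3-methoxyphenyl)-3,7-dioxabicyclo[3.3.0]octan-1-ol | COc1cc([C@H]2OC[C@@H]3[C@@H](c4ccc(OC)c(OC)c4)OC[C@]23O)ccc1O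
A2 | alternative 1 | (2S,3S)-3-[(3,4-dimethoxyphenyl)methyl]-2-[(4-hydroxy-3-methoxyphenyl)methyl]butane-1,2,4-triol | COc1cc(C[C@@](O)(CO)[C@H](CO)Cc2ccc(OC)c(OC)c2)ccc1O
A3 | alternative 2 | cis-fused 7-{4-[(tert-butyldimethylsilyl)oxy]-3-methoxyphenyl}-4-(3,4-dimethoxyphenyl)-1-[(triethylsilyl)oxy]-3-oxabicyclo[3.2.0]heptan-6-one, both aryl groups exo, configured as C1, C2, C5 and C6 of the target | COc1cc([C@H]2C(=O)[C@@H]3[C@@H](c4ccc(OC)c(OC)c4)OC[C@]23O[Si](CC)(CC)CC)ccc1O[Si](C)(C)C(C)(C)C
A4 | alternative 2 | {4-[(tert-butyldimethylsilyl)oxy]-3-methoxyphenyl}acetyl chloride | COc1cc(CC(Cl)=O)ccc1O[Si](C)(C)C(C)(C)C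
A5 | alternative 2 | (2S)-2-(3,4-dimethoxyphenyl)-4-[(triethylsilyl)oxy]-2,5-dihydrofuran | COc1ccc([C@H]2OCC(O[Si](CC)(CC)CC)=C2)cc1OC
A6 | alternative 3 | (1S,2R,5R,6S)-2-{4-[(tert-butyldimethylsilyl)oxy]-3-methoxyphenyl}-6-(3,4-dimethoxyphenyl)-1-hydroxy-3,7-dioxabicyclo[3.3.0]octan-4-one (identical with 17) | COc1cc([C@H]2OC(=O)[C@@H]3[C@@H](c4ccc(OC)c(OC)c4)OC[C@]23O)ccc1O[Si](C)(C)C(C)(C)C
A7 | alternative 3 | (5S,6R)-6-{4-[(tert-butyldimethylsilyl)oxy]-3-methoxyphenyl}-2-(3,4-dimethoxyphenyl)-1,3,7-trioxaspiro[4.4]nonan-8-one (acetal carbon unassigned) | COc1cc([C@H]2OC(=O)C[C@@]23OC(c4ccc(OC)c(OC)c4)OC3)ccc1O[Si](C)(C)C(C)(C)C
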